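The vessel holds 1.5 M of starting material, and the four new flasks differ in one setting: how long the reagent takes to run in.

| setting | Monday's | Sunday's | dusk | summer | midnight | spring |
|---|---|---|---|---|---|---|
| starting material | 1.5 M | 1.5 M | 1.5 M | 1.5 M | 1.5 M | 1.5 M |
| reagent | 0.50 equiv (fed, over 1.2 h) | 2 equiv (fed, over 1.2 h) | 1.00 equiv (fed, over 1.2 h) | 1.00 equiv (fed, over 2.5 h) | 1.00 equiv (fed, over 5.0 h) | 1.00 equiv (fed, over 10 h) |
| remark | run made earlier | run made earlier |  |  |  |  |
| time |  |  | 15 h | 15 h | 15 h | 15 h |

- Monday's (time / h: target / %, starting material / %): 2.00: 0.1, 95.6; 4.00: 1.4, 96.2; 6.00: 1.3, 94.5; 8.00: 3.5, 92.6; 10.0: 4.7, 89.0; 12.0: 4.5, 87.5; 15.0: 4.5, 84.5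
- Sunday's (time / h: target / %, starting material / %): 2.00: 0.3, 94.3; 4.00: 2.0, 85.2; 6.00: 4.8, 76.0; 8.00: 8.0, 70.1; 10.0: 13.6, 63.7; 12.0: 16.9, 59.0; 15.0: 20.2, 52.7

(standard deviation of a reading: 1 percentage point)

- the numbers in the tables scatter by 1 percentage point (one standard deviation)
- a reading or a percentage of target counts all its forms, free or not
- "hardly changes" means that all values lie within two and a half points (for a concentration: within two and a half percent of the largest)
- a reading of starting material is of its free form alone

- amount of target at the end, in percent of the starting material charged for dusk, summer, midnight, spring, in this order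
- how the row runs (rises, then falls / rises all the way / hardly changes / falls all the way / falls, then rises)

How much time does a slower feed cost you? The feed is steady, so the average portion of reagent arrives at its midpoint. I therefore take the end time minus half the feed time and call it the contact clock. It reads 14.4 h for dusk and 10.0 h for spring, and their quotient is the clock ratio 0.694.

What does that mean for the reagent? Work with the fraction left, not the fraction made. With equal charges reacting one for one at a rate that follows c(starting material) times c(reagent), the reciprocal of the fraction left, minus one, should grow nearly in step with the clock. Call that number used-over-left. Spring's should then be 0.694 of dusk's.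

What does it mean for target? Target comes one step later, so I expect it to grow faster than the clock. In Sunday's run, from 6.00 h to 12.0 h, the clock grew 2.11-fold and target 3.52-fold, as read. I therefore expect spring's target to lie between the clock ratio squared, 0.482, and the ratio itself, 0.694, of dusk's.

How large is the fall? Twice Monday's final target gives 9.00%, and half Sunday's gives 10.1%, so I put dusk near these. Even the mild end of that range then costs spring 2.8 percentage points by my reckoning, which lies outside the band for "hardly changes", so my row falls.

The forecast gives 10.5%, 9.6%, 8.2% and 5.7%, and says the row falls all the way, on the ground that “Slower dosing only delays everything”. Its first point lies above both of my figures for dusk.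

The flasks give 12.0%, 11.2%, 9.84% and 7.24%: falls all the way.

    intermediate → side product (k = 1.30 × 10⁻⁴ /min)
    intermediate → target (k = 0.00170 /min)
    starting material + reagent → intermediate (k = 2.50 × 10⁻⁴ /M/min)
    starting material + target ⇌ idle adduct, settled at all times (K = 0.510 /M)

Spring ends with 0.603 of dusk's target, and its used-over-left for reagent is 0.694 of dusk's, against the clock ratio 0.694. For midnight the clock ratio is 0.868, and its 78% of the charged reagent still unbound gives 0.870. In dusk at 6.71 h, the half-life of reagent by the first step, 36 h, is longer than the 6.8 h of intermediate by the path to target alone. Half of dusk's first-step turnover up to the end is done by 6.71 h, and half of its target-forming turnover up to the end by 9.61 h.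

Readings and results are calculated with constants of no real substance; noise was put on by code.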